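**Retrosynthetic overview**

1. Feature: ring E has oxygen at C1, C3, C5 and C6 and hydrogen at C2 and C4, and its C6 ether to ring F sits between the oxygenated carbons C1 and C5; this crowded ring is therefore not arylated at C6 but grown on the ring F oxygen.
2. Key disconnection: ring E ⇒ 4-aryloxy-3-ethoxycyclobutenone (aryl = F–G) + ethoxyacetylene; the benzannulation makes C1–C2 and C3–C4, recloses C1–C6 and leaves a single free hydroxyl, at C1.
3. Cyclobutenone ⇒ F–G aryloxyketene + ethoxyacetylene ((2+2)); F–G phenol ⇒ 3,4,5-trimethoxyphenol + 4-bromo-3,5-dimethoxybenzaldehyde (Ullmann coupling, then Baeyer–Villiger oxidation).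
4. Every other diaryl ether: phenol + formyl-activated aryl bromide (Ullmann), then Baeyer–Villiger oxidation turns the formyl group into the next phenol; rings D, C, B and A are appended in this order to the C1 oxygen of ring E, and BBr3 removes 14 methyl and 2 ethyl groups last.
5. Ring order: G and F are bought as arenes, E is the only ring formed (step 6), and D, C, B and A are bought arenes added after it.

Key step: step 6

Remark: the target has no stereocentre; rings are lettered A to G in the order of the target SMILES and numbered from the first-written atom. Compounds 12, 14 and 16 are racemic and their sp3 centres vanish on aromatisation.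

**Route**

Step 1
Reactants: 1 3,4,5-trimethoxyphenol; 2 4-bromo-3,5-dimethoxybenzaldehyde
Product: 3 3,5-dimethoxy-4-(3,4,5-trimethoxyphenoxy)benzaldehyde (F–G aldehyde)
Conditions: CuI (10 mol %), picolinic acid (20 mol %), K3PO4, DMSO, 100 °C, Ar
Reagents that add atoms: none
Why: Copper-catalysed Ullmann diaryl ether synthesis; the bromide of 2 is activated by the para formyl group, the picolinic acid ligand tolerates the two flanking methoxy groups, and phenol 1 is unhindered and electron-rich.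

Step 2
Reactants: 3 F–G aldehyde
Product: 5 3,5-dimethoxy-4-(3,4,5-trimethoxyphenoxy)phenol (F–G phenol), via aryl formate 4 (not isolated)
Conditions: mCPBA, CH2Cl2, 0 °C to rt; NaHCO3 wash; then K2CO3 (cat.), MeOH, rt
Reagents that add atoms: mCPBA, OOC(=O)c1cccc(Cl)c1
Why: Baeyer–Villiger (Dakin-type) oxidation; the oxygen-rich aryl group migrates in preference to hydride, as it does in 3,4,5-trimethoxybenzaldehyde, and the aryl formate is methanolysed to the phenol.

Step 3
Reactants: 5 F–G phenol; 6 ethyl bromoacetate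
Product: 8 [3,5-dimethoxy-4-(3,4,5-trimethoxyphenoxy)phenoxy]acetic acid, via ethyl aryloxyacetate 7 (not isolated)
Conditions: K2CO3, acetone, reflux; then LiOH·H2O, THF/H2O, rt; 1 M HCl
Reagents that add atoms: lithium hydroxide, [Li+].[OH-]
Why: Williamson ether synthesis of the unhindered phenoxide with the α-bromo ester, followed by saponification of the ethyl ester.

Step 4
Reactants: 8 aryloxyacetic acid
Product: 9 [3,5-dimethoxy-4-(3,4,5-trimethoxyphenoxy)phenoxy]acetyl chloride
Conditions: (COCl)2, DMF (cat.), CH2Cl2, 0 °C to rt; evaporate, use at once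
Reagents that add atoms: oxalyl chloride, ClC(=O)C(=O)Cl
Why: Vilsmeier-type chlorination of the acid by oxalyl chloride and catalytic DMF; no Lewis acid is present and the mixture stays cold, so the electron-rich ring F should not be acylated.

Step 5
Reactants: 9 aryloxyacetyl chloride; 10 ethoxyacetylene
Product: 12 rac-4-[3,5-dimethoxy-4-(3,4,5-trimethoxyphenoxy)phenoxy]-3-ethoxycyclobut-2-en-1-one, via aryloxyketene 11 (not isolated)
Conditions: 10 (3 equiv), Et3N (slow addition), Et2O, 0 °C to rt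
Reagents that add atoms: none
Why: Dehydrochlorination gives the aryloxyketene, which undergoes the known polarised (2+2) ketene–ynol ether cycloaddition, the ketene carbonyl carbon bonding to the unsubstituted alkyne carbon; the single stereocentre at C4 forms as a racemate and is removed in step 6.

Step 6
Reactants: 12 4-aryloxy-3-ethoxycyclobutenone; 10 ethoxyacetylene
Product: 17 2-[3,5-dimethoxy-4-(3,4,5-trimethoxyphenoxy)phenoxy]-3,5-diethoxyphenol (E–F–G phenol), via vinylketene 13 (not isolated), via vinylcyclobutenone 14 (not isolated), via dienylketene 15 (not isolated), via cyclohexadienone 16 (not isolated)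
Conditions: 10 (5 equiv), toluene, sealed tube, 90 °C, then 110 °C; then K2CO3 (cat.), MeOH, rt
Reagents that add atoms: none
Why: Danheiser benzannulation, the known thermal reaction of cyclobutenones with alkoxyacetylenes that gives resorcinol monoethers, is the closest and direct precedent. Four-electron electrocyclic opening of 12 gives vinylketene 13, whose ketene C=C adds ethoxyacetylene in a polarised (2+2) cycloaddition to give 14, and this forms the C1–C2 and C3–C4 bonds of ring E. 14 opens in a second four-electron step to dienylketene 15, and ring E is closed by a six-electron disrotatory electrocyclisation that joins the ketene carbon (C1) to the aryloxy-bearing carbon (C6); dienone 16 then tautomerises to phenol 17. No stereocentre remains, because the sp3 centres of 12, 14 and 16 are lost on the way to the arene. The selectivity needed is regiochemical: the electrophilic ketene carbonyl carbon bonds to the nucleophilic unsubstituted carbon of the ynol ether, so the new ethoxy group lands at C3, meta to the C1 hydroxyl, and the ring F ether lands at C6 next to it. The C4 aryloxy donor of 12 rotates outward on opening, which should lower the opening temperature to a range that ethoxyacetylene tolerates and keeps the aryloxy group on the outer side of the triene terminus; all atoms of 12 and 10 end in 17, and the basic methanol treatment only returns product that a ketene has O-acylated.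

Step 7
Reactants: 17 E–F–G phenol; 2 4-bromo-3,5-dimethoxybenzaldehyde
Product: 18 4-{2-[3,5-dimethoxy-4-(3,4,5-trimethoxyphenoxy)phenoxy]-3,5-diethoxyphenoxy}-3,5-dimethoxybenzaldehyde (D–E–F–G aldehyde)
Conditions: CuI (20 mol %), picolinic acid (40 mol %), K3PO4, DMSO, 100 °C, Ar
Reagents that add atoms: none
Why: Ullmann diaryl ether synthesis; the C1 hydroxyl of ring E is the only nucleophile in 17 and the para formyl group activates the doubly ortho-substituted bromide.

Step 8
Reactants: 18 D–E–F–G aldehyde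
Product: 20 D–E–F–G phenol (the formyl group of 18 replaced by hydroxyl), via aryl formate 19 (not isolated)
Conditions: mCPBA, CH2Cl2, 0 °C to rt; NaHCO3 wash; then K2CO3 (cat.), MeOH, rt
Reagents that add atoms: mCPBA, OOC(=O)c1cccc(Cl)c1
Why: Baeyer–Villiger oxidation with aryl migration as in step 2; the formate shields the new phenol from the peracid until methanolysis.

Step 9
Reactants: 20 D–E–F–G phenol; 21 2-bromo-3,4,5-trimethoxybenzaldehyde
Product: 22 C–D–E–F–G aldehyde (3,4,5-trimethoxybenzaldehyde bearing at C2 the ring D oxygen of 20)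
Conditions: CuI (20 mol %), picolinic acid (40 mol %), K3PO4, DMSO, 100 °C, Ar
Reagents that add atoms: none
Why: Ullmann diaryl ether synthesis; the ring D phenol is flanked only by hydrogens and the bromide of 21 is activated by its ortho formyl group.

Step 10
Reactants: 22 C–D–E–F–G aldehyde
Product: 24 C–D–E–F–G phenol (the formyl group of 22 replaced by hydroxyl), via aryl formate 23 (not isolated)
Conditions: mCPBA, CH2Cl2, 0 °C to rt; NaHCO3 wash; then K2CO3 (cat.), MeOH, rt
Reagents that add atoms: mCPBA, OOC(=O)c1cccc(Cl)c1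
Why: Baeyer–Villiger oxidation; the ring C aryl group carries an ortho aryloxy and a para methoxy donor and should migrate cleanly.

Step 11
Reactants: 24 C–D–E–F–G phenol; 2 4-bromo-3,5-dimethoxybenzaldehyde
Product: 25 B–C–D–E–F–G aldehyde (3,5-dimethoxybenzaldehyde bearing at C4 the ring C oxygen of 24)
Conditions: CuI (20 mol %), picolinic acid (40 mol %), K3PO4, DMSO, 100 °C, Ar
Reagents that add atoms: none
Why: Ullmann diaryl ether synthesis of the same steric class as step 7, an ortho-aryloxy phenol with the formyl-activated bromide.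

Step 12
Reactants: 25 B–C–D–E–F–G aldehyde
Product: 27 B–C–D–E–F–G phenol (the formyl group of 25 replaced by hydroxyl), via aryl formate 26 (not isolated)
Conditions: mCPBA, CH2Cl2, 0 °C to rt; NaHCO3 wash; then K2CO3 (cat.), MeOH, rt
Reagents that add atoms: mCPBA, OOC(=O)c1cccc(Cl)c1
Why: Baeyer–Villiger oxidation as in steps 2 and 8.

Step 13
Reactants: 27 B–C–D–E–F–G phenol; 2 4-bromo-3,5-dimethoxybenzaldehyde
Product: 28 A–B–C–D–E–F–G aldehyde (3,5-dimethoxybenzaldehyde bearing at C4 the ring B oxygen of 27)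
Conditions: CuI (20 mol %), picolinic acid (40 mol %), K3PO4, DMSO, 100 °C, Ar
Reagents that add atoms: none
Why: Ullmann diaryl ether synthesis; the ring B phenol is unhindered and the bromide is activated as before.

Step 14
Reactants: 28 heptamer aldehyde
Product: 30 heptamer phenol (ring A C1 hydroxyl free; 14 methyl and 2 ethyl ethers), via aryl formate 29 (not isolated)
Conditions: mCPBA, CH2Cl2, 0 °C to rt; NaHCO3 wash; then K2CO3 (cat.), MeOH, rt
Reagents that add atoms: mCPBA, OOC(=O)c1cccc(Cl)c1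
Why: Baeyer–Villiger oxidation; the hydroxyl it reveals is the C1 hydroxyl of ring A in the target, so no capping is needed.

Step 15
Reactants: 30 heptamer phenol
Product: 31 CNP0351377.0 (target)
Conditions: BBr3 (excess), CH2Cl2, −78 °C to rt, Ar; then H2O, 0 °C
Reagents that add atoms: none
Why: Lewis-acid-mediated cleavage of all sixteen alkyl aryl ethers by BBr3 (bromide attack on the O-alkyl carbon of the borate complex); diaryl ethers are inert to the reagent.

**Compound list**

1 | 3,4,5-trimethoxyphenol | COc1cc(O)cc(OC)c1OC | starting material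
2 | 4-bromo-3,5-dimethoxybenzaldehyde | COc1cc(C=O)cc(OC)c1Br | starting material
3 | 3,5-dimethoxy-4-(3,4,5-trimethoxyphenoxy)benzaldehyde | O=Cc1cc(OC)c(Oc2cc(OC)c(OC)c(OC)c2)c(OC)c1 | intermediate
4 | 3,5-dimethoxy-4-(3,4,5-trimethoxyphenoxy)phenyl formate (formed in situ) | O=COc1cc(OC)c(Oc2cc(OC)c(OC)c(OC)c2)c(OC)c1 | intermediate
5 | 3,5-dimethoxy-4-(3,4,5-trimethoxyphenoxy)phenol | Oc1cc(OC)c(Oc2cc(OC)c(OC)c(OC)c2)c(OC)c1 | intermediate
6 | ethyl bromoacetate | CCOC(=O)CBr | starting material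
7 | ethyl [3,5-dimethoxy-4-(3,4,5-trimethoxyphenoxy)phenoxy]acetate (formed in situ) | CCOC(=O)COc1cc(OC)c(Oc2cc(OC)c(OC)c(OC)c2)c(OC)c1 | intermediate
8 | [3,5-dimethoxy-4-(3,4,5-trimethoxyphenoxy)phenoxy]acetic acid | OC(=O)COc1cc(OC)c(Oc2cc(OC)c(OC)c(OC)c2)c(OC)c1 | intermediate
9 | [3,5-dimethoxy-4-(3,4,5-trimethoxyphenoxy)phenoxy]acetyl chloride | ClC(=O)COc1cc(OC)c(Oc2cc(OC)c(OC)c(OC)c2)c(OC)c1 | intermediate
10 | ethoxyacetylene | CCOC#C | starting material
11 | 2-[3,5-dimethoxy-4-(3,4,5-trimethoxyphenoxy)phenoxy]ethenone (aryloxyketene, formed in situ) | O=C=COc1cc(OC)c(Oc2cc(OC)c(OC)c(OC)c2)c(OC)c1 | intermediate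
12 | rac-4-[3,5-dimethoxy-4-(3,4,5-trimethoxyphenoxy)phenoxy]-3-ethoxycyclobut-2-en-1-one | O=C1C=C(OCC)C1Oc2cc(OC)c(Oc3cc(OC)c(OC)c(OC)c3)c(OC)c2 | intermediate
13 | (3Z)-4-aryloxy-3-ethoxybuta-1,3-dien-1-one, aryl = F–G unit (vinylketene, formed in situ) | O=C=C/C(OCC)=C/Oc1cc(OC)c(Oc2cc(OC)c(OC)c(OC)c2)c(OC)c1 | intermediate
14 | rac-4-[(Z)-2-aryloxy-1-ethoxyethenyl]-3-ethoxycyclobut-2-en-1-one, aryl = F–G unit (formed in situ) | O=C1C=C(OCC)C1/C(OCC)=C/Oc2cc(OC)c(Oc3cc(OC)c(OC)c(OC)c3)c(OC)c2 | intermediate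
15 | (3E,5Z)-6-aryloxy-3,5-diethoxyhexa-1,3,5-trien-1-one, aryl = F–G unit (dienylketene, formed in situ) | O=C=C/C(OCC)=C\C(OCC)=C\Oc1cc(OC)c(Oc2cc(OC)c(OC)c(OC)c2)c(OC)c1 | intermediate
16 | rac-6-aryloxy-3,5-diethoxycyclohexa-2,4-dien-1-one, aryl = F–G unit (formed in situ) | O=C1C=C(OCC)C=C(OCC)C1Oc2cc(OC)c(Oc3cc(OC)c(OC)c(OC)c3)c(OC)c2 | intermediate
17 | 2-[3,5-dimethoxy-4-(3,4,5-trimethoxyphenoxy)phenoxy]-3,5-diethoxyphenol (E–F–G phenol) | Oc1cc(OCC)cc(OCC)c1Oc2cc(OC)c(Oc3cc(OC)c(OC)c(OC)c3)c(OC)c2 | intermediate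
18 | D–E–F–G aldehyde | O=Cc1cc(OC)c(Oc2cc(OCC)cc(OCC)c2Oc3cc(OC)c(Oc4cc(OC)c(OC)c(OC)c4)c(OC)c3)c(OC)c1 | intermediate
19 | D–E–F–G aryl formate (formed in situ) | O=COc1cc(OC)c(Oc2cc(OCC)cc(OCC)c2Oc3cc(OC)c(Oc4cc(OC)c(OC)c(OC)c4)c(OC)c3)c(OC)c1 | intermediate
20 | D–E–F–G phenol | Oc1cc(OC)c(Oc2cc(OCC)cc(OCC)c2Oc3cc(OC)c(Oc4cc(OC)c(OC)c(OC)c4)c(OC)c3)c(OC)c1 | intermediate
21 | 2-bromo-3,4,5-trimethoxybenzaldehyde | O=Cc1cc(OC)c(OC)c(OC)c1Br | starting material
22 | C–D–E–F–G aldehyde | O=Cc1cc(OC)c(OC)c(OC)c1Oc2cc(OC)c(Oc3cc(OCC)cc(OCC)c3Oc4cc(OC)c(Oc5cc(OC)c(OC)c(OC)c5)c(OC)c4)c(OC)c2 | intermediate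
23 | C–D–E–F–G aryl formate (formed in situ) | O=COc1cc(OC)c(OC)c(OC)c1Oc2cc(OC)c(Oc3cc(OCC)cc(OCC)c3Oc4cc(OC)c(Oc5cc(OC)c(OC)c(OC)c5)c(OC)c4)c(OC)c2 | intermediate
24 | C–D–E–F–G phenol | Oc1cc(OC)c(OC)c(OC)c1Oc2cc(OC)c(Oc3cc(OCC)cc(OCC)c3Oc4cc(OC)c(Oc5cc(OC)c(OC)c(OC)c5)c(OC)c4)c(OC)c2 | intermediate
25 | B–C–D–E–F–G aldehyde | O=Cc1cc(OC)c(Oc2cc(OC)c(OC)c(OC)c2Oc3cc(OC)c(Oc4cc(OCC)cc(OCC)c4Oc5cc(OC)c(Oc6cc(OC)c(OC)c(OC)c6)c(OC)c5)c(OC)c3)c(OC)c1 | intermediate
26 | B–C–D–E–F–G aryl formate (formed in situ) | O=COc1cc(OC)c(Oc2cc(OC)c(OC)c(OC)c2Oc3cc(OC)c(Oc4cc(OCC)cc(OCC)c4Oc5cc(OC)c(Oc6cc(OC)c(OC)c(OC)c6)c(OC)c5)c(OC)c3)c(OC)c1 | intermediate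
27 | B–C–D–E–F–G phenol | Oc1cc(OC)c(Oc2cc(OC)c(OC)c(OC)c2Oc3cc(OC)c(Oc4cc(OCC)cc(OCC)c4Oc5cc(OC)c(Oc6cc(OC)c(OC)c(OC)c6)c(OC)c5)c(OC)c3)c(OC)c1 | intermediate
28 | A–B–C–D–E–F–G aldehyde | O=Cc1cc(OC)c(Oc2cc(OC)c(Oc3cc(OC)c(OC)c(OC)c3Oc4cc(OC)c(Oc5cc(OCC)cc(OCC)c5Oc6cc(OC)c(Oc7cc(OC)c(OC)c(OC)c7)c(OC)c6)c(OC)c4)c(OC)c2)c(OC)c1 | intermediate
29 | A–B–C–D–E–F–G aryl formate (formed in situ) | O=COc1cc(OC)c(Oc2cc(OC)c(Oc3cc(OC)c(OC)c(OC)c3Oc4cc(OC)c(Oc5cc(OCC)cc(OCC)c5Oc6cc(OC)c(Oc7cc(OC)c(OC)c(OC)c7)c(OC)c6)c(OC)c4)c(OC)c2)c(OC)c1 | intermediate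
30 | heptamer phenol (ring A C1 hydroxyl free, all other oxygens alkylated) | Oc1cc(OC)c(Oc2cc(OC)c(Oc3cc(OC)c(OC)c(OC)c3Oc4cc(OC)c(Oc5cc(OCC)cc(OCC)c5Oc6cc(OC)c(Oc7cc(OC)c(OC)c(OC)c7)c(OC)c6)c(OC)c4)c(OC)c2)c(OC)c1 | intermediate
31 | CNP0351377.0 | Oc1cc(O)c(Oc2cc(O)c(Oc3cc(O)c(O)c(O)c3Oc3cc(O)c(Oc4cc(O)cc(O)c4Oc4cc(O)c(Oc5cc(O)c(O)c(O)c5)c(O)c4)c(O)c3)c(O)c2)c(O)c1 | target

**Step count**

Total: 15 steps. Longest linear sequence: 15 steps (1 to 31).

**Steps most likely to fail**

Step 6. Ring opening of the vinylogous-ester cyclobutenone 12 may need a temperature at which ethoxyacetylene fragments to ketene and ethylene, so that the vinylketene dimerises or polymerises before it is trapped. The fallback sets out from 5 and comes back at 17; ring E is then bought as a benzaldehyde instead of being built. Commercial 3,5-dihydroxybenzaldehyde is O-ethylated (EtI, K2CO3, DMF) to 3,5-diethoxybenzaldehyde F1 and brominated next to the formyl group (NBS, MeCN) to 2-bromo-3,5-diethoxybenzaldehyde F2. Ullmann coupling of F2 with phenol 5 (CuI, picolinic acid, K3PO4, DMSO) should give 2-[3,5-dimethoxy-4-(3,4,5-trimethoxyphenoxy)phenoxy]-3,5-diethoxybenzaldehyde F3. Baeyer–Villiger oxidation (mCPBA) through the aryl formate F4 and methanolysis then returns 17. This gives up the advantage of the main route, since the crowded C6 ether is made by arylation.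

Step 5. The aryloxyketene may dimerise, or acylate the product, faster than it adds to the ynol ether, and the enol ether of 12 may hydrolyse during purification. The fallback sets out from 5 and comes back at 12; the C4–O bond is made by substitution instead of cycloaddition. Commercial diethyl squarate is reduced (LiAlH(OtBu)3, THF, −78 °C) to 2,3-diethoxy-4-hydroxycyclobut-2-en-1-one F5, which loses ethanol on brief treatment with HCl in CH2Cl2 to give 3-ethoxycyclobut-3-ene-1,2-dione F6. A second hydride reduction at the carbonyl next to the ethoxy-bearing carbon, the one outside the vinylogous ester, should give 3-ethoxy-4-hydroxycyclobut-2-en-1-one F7. Mitsunobu etherification of F7 with phenol 5 (PPh3, DIAD, THF, 0 °C) then gives 12.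

Step 15. Cleavage of sixteen ethers may stop short at the ethyl ethers and the crowded methyl ethers, and the pyrogallol-type rings may oxidise in air during isolation of the free polyphenol. The fallback sets out from 30 and comes back at 31. The ethers are cleaved with AlCl3 and ethanethiol (hard acid with soft nucleophile; CH2Cl2, 0 °C to rt), and the crude polyphenol is acetylated at once (Ac2O, pyridine) to the heptadecaacetate F8. F8 can be purified on silica gel and stored; acid methanolysis (HCl in MeOH, rt, Ar) then releases 31.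

**Further compounds**

F1 | step 6 | 3,5-diethoxybenzaldehyde | O=Cc1cc(OCC)cc(OCC)c1
F2 | step 6 | 2-bromo-3,5-diethoxybenzaldehyde | O=Cc1cc(OCC)cc(OCC)c1Br
F3 | step 6 | 2-[3,5-dimethoxy-4-(3,4,5-trimethoxyphenoxy)phenoxy]-3,5-diethoxybenzaldehyde | O=Cc1cc(OCC)cc(OCC)c1Oc2cc(OC)c(Oc3cc(OC)c(OC)c(OC)c3)c(OC)c2
F4 | step 6 | 2-[3,5-dimethoxy-4-(3,4,5-trimethoxyphenoxy)phenoxy]-3,5-diethoxyphenyl formate | O=COc1cc(OCC)cc(OCC)c1Oc2cc(OC)c(Oc3cc(OC)c(OC)c(OC)c3)c(OC)c2
F5 | step 5 | rac-2,3-diethoxy-4-hydroxycyclobut-2-en-1-one | O=C1C(OCC)=C(OCC)C1O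
F6 | step 5 | 3-ethoxycyclobut-3-ene-1,2-dione | O=C1C=C(OCC)C1=O
F7 | step 5 | rac-3-ethoxy-4-hydroxycyclobut-2-en-1-one | O=C1C=C(OCC)C1O
F8 | step 15 | heptadecaacetate of 31 | CC(=O)Oc1cc(OC(C)=O)c(Oc2cc(OC(C)=O)c(Oc3cc(OC(C)=O)c(OC(C)=O)c(OC(C)=O)c3Oc4cc(OC(C)=O)c(Oc5cc(OC(C)=O)cc(OC(C)=O)c5Oc6cc(OC(C)=O)c(Oc7cc(OC(C)=O)c(OC(C)=O)c(OC(C)=O)c7)c(OC(C)=O)c6)c(OC(C)=O)c4)c(OC(C)=O)c2)c(OC(C)=O)c1
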